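You ask how much target the green flask holds at 8.0 d, and which single move is worth making then.

- green: substrate 0.017 M; coupling partner 0.0102 M; the very flask that is asked about, followed so far
- flask: substrate 0.017 M; coupling partner 0.0102 M; time 8.0 d

green run (percent of the substrate charged)

| time / h | target / % | substrate / % |
|---|---|---|
| 12.0 | 18.4 | 69.3 |
| 40.0 | 26.1 | 53.3 |
| 72.0 | 26.8 | 49.2 |
| 96.0 | 26.6 | 48.3 |
| 144 | 27.3 | 48.4 |
| 192 | 27.0 | 48.0 |

(each reading ± 0.5 percentage points)

- gamma: at 8.0 d take out 90% of the by-product then present, then wait 15 d
- eta: at 8.0 d add substrate, 50.0% of the amount charged, then wait 15 d
- theta: change nothing and wait 15 d more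
- zeta: at 8.0 d add coupling partner, 50.0% of the amount charged, then wait 15 d

- target, in percent of the substrate first charged, at 8.0 d
- what to do for the largest gain in target; "none" if nothing gains more than 2 percentage points (gamma / eta / theta / zeta / none)
- target present, in percent of the substrate first charged, after theta
- target present, in percent of the substrate first charged, after zeta

- additions bring no volume worth counting
- the analysis behind the earlier runs scatters by 0.5 percentage points, standard deviation

Your forecast reads 27% now, 27% after theta and 30.5% after zeta, and it picks gamma: “Removing 90% of the by-product should pull the most”. I agree on the first two and part from it on the rest.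

The last green readings, from 72.0 h on, average 26.9%, so that is my number for now and, unchanged, for theta. The green run has lost 52.0% of 0.017 M substrate against 0.0102 M coupling partner, which is 0.867 of substrate lost per partner charged; I call this ratio w, the partner coverage, and carry it. If one partner goes per substrate, the partner not accounted for is 0.00136 M, less than the 0.00816 M of substrate still free. So I read the coupling partner as the limiting reagent, and I expect no gain from eta.

Zeta adds 0.00510 M of partner. At coverage w, with 0.518 of lost substrate appearing as target, I reckon 13 percentage points more, or 40.4%, higher than your figure. I pick zeta.

The green flask gives 26.4% at 8.0 d, and 26.4% after theta. Zeta gains most, 9.1 points to 35.5%, against 5.7 points for gamma and 0.027 points for eta, so my 13 points stood too high.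

    substrate + coupling partner ⇌ intermediate (K = 3500 M⁻¹, k = 5.10 M⁻¹ h⁻¹)
    intermediate ⇌ target + by-product (K = 0.0130 M, k = 0.260 h⁻¹)
    2 coupling partner → self-condensation product (k = 1.00 M⁻¹ h⁻¹)
    target ⇌ isomer of the product (K = 0.460, k = 0.0250 h⁻¹)
    target → over-reaction product (k = 1.30 × 10⁻⁵ h⁻¹)

In the green flask, free coupling partner stands at 0.789% of its charge at 192 h. That share, added to the coverage w and to the 12.5% of the partner charge held as self-condensation product, comes to 0.999. For the same recipe with 0.0026 M of coupling partner, w gives 86.7% of the substrate left, and that flask holds 85.2%.

(The runs are simulated on assumed constants.)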